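**Strategy**

The oxolane ring (O1, aryl-bearing C2, hydroxymethyl-bearing C3, aroyl-bearing C4, methylene C5) is divided into a C2–O1 unit and a C3–C4–C5 unit. O1 and benzylic C2 are the carbonyl of an aryl aldehyde; C3 and C5 both lie β to the C4 aroyl ketone. An α-methylene aryl ketone with an oxazolidinone imide carbonyl on C3 therefore serves as an ambiphilic three-carbon partner. In one pot its boron dienolate adds through C3 to the aldehyde (C2–C3, both centres auxiliary-controlled) and the C2 alkoxide closes onto the enone terminus C5 (O1–C5), C4 settling trans. The aldehyde already carries the erythro 8-O-4′ side chain; the imide carbonyl later becomes the hydroxymethyl group.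

Key step: step 11

**Remarks**

- Abbreviations used in names: ArA = 4-{[(4R,5S)-4-(4-benzyloxy-3-methoxyphenyl)-2,2-dimethyl-1,3-dioxan-5-yl]oxy}-3,5-dimethoxyphenyl; ArB = 4-benzyloxy-3,5-dimethoxyphenyl.
- Assumption on the chemistry of step 3: the titanium-mediated anti-glycolate aldol is taken to set the aryloxy-bearing α-centre under auxiliary control, and the auxiliary enantiomer is chosen to deliver the (2R,3R) adduct.

**Route**

Step 1
Reactants: 1 4-bromo-2,6-dimethoxyphenol; 2 bromoacetic acid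
Product: 3 2-(4-bromo-2,6-dimethoxyphenoxy)acetic acid
Conditions: NaH (2.5 equiv), THF/DMF, 0 to 60 °C; then 1 M HCl
Reagents that add atoms: none
Why: Williamson ether synthesis, the sodium phenoxide displacing bromide from sodium bromoacetate by SN2; no stereocentre is formed.

Step 2
Reactants: 3 2-(4-bromo-2,6-dimethoxyphenoxy)acetic acid; 4 4-benzyl-1,3-oxazolidine-2-thione (enantiomer matched to the required (2R,3R) configuration of 9)
Product: 6 4-benzyl-3-[2-(4-bromo-2,6-dimethoxyphenoxy)acetyl]-1,3-oxazolidine-2-thione, via mixed pivalic anhydride 5 (not isolated)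
Conditions: PivCl, Et3N, THF, −20 °C; then 4, LiCl, −20 °C to rt
Reagents that add atoms: none
Why: N-acylation of the auxiliary through the mixed pivalic anhydride, the hindered pivaloyl carbonyl directing attack to the aryloxyacetyl carbonyl.

Step 3
Reactants: 6 4-benzyl-3-[2-(4-bromo-2,6-dimethoxyphenoxy)acetyl]-1,3-oxazolidine-2-thione; 7 4-(benzyloxy)-3-methoxybenzaldehyde
Product: 9 4-benzyl-3-[(2R,3R)-3-(4-benzyloxy-3-methoxyphenyl)-2-(4-bromo-2,6-dimethoxyphenoxy)-3-hydroxypropanoyl]-1,3-oxazolidine-2-thione, via chlorotitanium enolate 8 (not isolated)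
Conditions: TiCl4 (1.1 equiv), i-Pr2NEt (1.1 equiv), CH2Cl2, −78 °C; then 7 precomplexed with TiCl4 (2.5 equiv), −78 °C
Reagents that add atoms: none
Why: Titanium-mediated anti-glycolate aldol of an N-glycolyl oxazolidinethione, in which the (Z)-chlorotitanium enolate adds to the TiCl4-activated aldehyde through an open transition state; the auxiliary benzyl group should fix the aryloxy-bearing α-centre and the open geometry the anti (erythro) benzylic carbinol.

Step 4
Reactants: 9 the anti-aldol adduct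
Product: 10 (1R,2S)-1-(4-benzyloxy-3-methoxyphenyl)-2-(4-bromo-2,6-dimethoxyphenoxy)propane-1,3-diol
Conditions: NaBH4, THF/H2O, 0 °C to rt
Reagents that add atoms: none
Why: Reductive cleavage of the activated N-acyl oxazolidinethione by borohydride gives the primary alcohol and returns the auxiliary, without touching the two stereocentres or the aryl bromide.

Step 5
Reactants: 10 the erythro diol
Product: 11 (4R,5S)-4-(4-benzyloxy-3-methoxyphenyl)-5-(4-bromo-2,6-dimethoxyphenoxy)-2,2-dimethyl-1,3-dioxane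
Conditions: Me2C(OMe)2, PPTS (cat.), acetone, rt
Reagents that add atoms: 2,2-dimethoxypropane, COC(C)(C)OC
Why: Acid-catalysed transacetalisation closes the six-membered isopropylidene acetal across the 1,3-diol, masking both hydroxyls against organolithium, hydride and MnO2 in later steps.

Step 6
Reactants: 11 the bromo acetonide
Product: 13 ArA-carbaldehyde (4-{[(4R,5S)-4-(4-benzyloxy-3-methoxyphenyl)-2,2-dimethyl-1,3-dioxan-5-yl]oxy}-3,5-dimethoxybenzaldehyde), via aryllithium 12 (not isolated)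
Conditions: n-BuLi, THF, −78 °C; DMF, −78 °C to rt; H2O
Reagents that add atoms: N,N-dimethylformamide, CN(C)C=O
Why: Bromine–lithium exchange followed by formylation of the aryllithium with DMF (Bouveault aldehyde synthesis); the acetal and the ethers are inert at −78 °C.

Step 7
Reactants: 1 4-bromo-2,6-dimethoxyphenol
Product: 14 2-(benzyloxy)-5-bromo-1,3-dimethoxybenzene
Conditions: BnBr, K2CO3, DMF, rt
Reagents that add atoms: benzyl bromide, BrCc1ccccc1
Why: Williamson O-benzylation of the phenol.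

Step 8
Reactants: 14 2-(benzyloxy)-5-bromo-1,3-dimethoxybenzene; 15 succinic anhydride
Product: 17 4-ArB-4-oxobutanoic acid, via aryllithium 16 (not isolated)
Conditions: n-BuLi, THF, −78 °C; inverse addition to 15 (2 equiv), THF, −78 °C to rt; 1 M HCl
Reagents that add atoms: none
Why: Bromine–lithium exchange and acylation of the aryllithium by the cyclic anhydride; ring opening gives a carboxylate, and inverse addition keeps the new ketone from a second addition.

Step 9
Reactants: 17 4-ArB-4-oxobutanoic acid; 18 (S)-4-benzyl-1,3-oxazolidin-2-one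
Product: 20 (S)-4-benzyl-3-(4-ArB-4-oxobutanoyl)-1,3-oxazolidin-2-one, via mixed pivalic anhydride 19 (not isolated)
Conditions: PivCl, Et3N, THF, −20 °C; then 18, LiCl, rt
Reagents that add atoms: none
Why: N-acylation of the oxazolidinone through the mixed pivalic anhydride under LiCl/Et3N activation.

Step 10
Reactants: 20 the saturated keto imide
Product: 21 (S)-4-benzyl-3-[3-(ArB-carbonyl)but-3-enoyl]-1,3-oxazolidin-2-one
Conditions: (CH2O)n, i-Pr2NH·TFA, TFA (cat.), THF, reflux
Reagents that add atoms: paraformaldehyde (as formaldehyde), C=O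
Why: Mannich-type α-methylenation (aminomethylation then elimination) at the only enolisable position of the aryl ketone; the imide α-CH2 does not enolise under the acidic amine-salt conditions.

Step 11
Reactants: 13 ArA-carbaldehyde; 21 the α-methylene keto imide
Product: 24 (S)-4-benzyl-3-{[(2S,3S,4S)-2-ArA-4-(ArB-carbonyl)oxolan-3-yl]carbonyl}-1,3-oxazolidin-2-one, via dibutylboron dienolate 22 (not isolated), via syn-aldol adduct 23 (not isolated)
Conditions: Bu2BOTf (1.2 equiv), i-Pr2NEt (1.4 equiv), CH2Cl2, −78 to 0 °C; 13, −78 to 0 °C; then MeOH (5 equiv), DBU (2 equiv), 0 °C to rt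
Reagents that add atoms: none
Why: Soft enolisation of 21 gives the (Z)-boron dienolate 22, which adds through its α-carbon (C3) to aldehyde 13 in a closed Zimmerman–Traxler chair to give 23; after methanolysis of the borinate, DBU generates the C2 alkoxide, which adds to the terminal carbon C5 of the α-methylene aryl ketone (intramolecular oxa-Michael addition) and the resulting enolate is protonated at C4. The closest known reactions are the Evans boron syn aldol of β,γ-unsaturated (crotonyl-type) imide dienolates and the base-mediated cyclisation of homoallylic alcohols onto 2-sulfonyl- or 2-acyl-substituted alkenes. The oxolane closes in the 5-endo-trig mode, formally disfavoured but reversible and thermodynamically driven for alkoxides adding to polarised acceptors. C3 is set by the benzyl group of the (S)-oxazolidinone shielding one enolate face, C2 by the chair transition state of the (Z)-enolate (syn aldol, which corresponds to 2,3-trans in the ring), and C4 by equilibration α to the ketone, which places the aroyl group trans to C3. The step needs α- over γ-attack of the dienolate (secured by the cyclic boron transition state), reagent control over the remote dioxane stereocentres (secured by the auxiliary), and ring closure faster than migration of the exocyclic double bond (the imide α-hydrogen is held near the carbonyl plane by 1,3-allylic strain and is kinetically non-acidic).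

Step 12
Reactants: 24 the oxolane imide
Product: 25 [(2S,3R,4S)-2-ArA-4-[ArB(hydroxy)methyl]oxolan-3-yl]methanol (both carbinol epimers)
Conditions: LiBH4, THF, H2O (1 equiv), 0 °C to rt
Reagents that add atoms: none
Why: LiBH4 cleaves the imide reductively to the C3 hydroxymethyl group and also reduces the aryl ketone; the new carbinol centre is of no consequence because it is re-oxidised in step 13.

Step 13
Reactants: 25 the diol
Product: 26 (2S,3R,4S)-2-ArA-4-(ArB-carbonyl)-3-(hydroxymethyl)oxolane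
Conditions: MnO2 (activated, excess), CH2Cl2, rt
Reagents that add atoms: none
Why: MnO2 oxidises the secondary benzylic alcohol selectively over the primary aliphatic alcohol (benzylic alcohol oxidation); C4 keeps its trans configuration, and the trans hydroxymethyl group cannot form a hemiketal with the ketone.

Step 14
Reactants: 26 the keto alcohol acetonide
Product: 27 (2S,3R,4S)-4-(ArB-carbonyl)-3-(hydroxymethyl)-2-{4-[(1R,2S)-1-(4-benzyloxy-3-methoxyphenyl)-1,3-dihydroxypropan-2-yl]oxy-3,5-dimethoxyphenyl}oxolane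
Conditions: AcOH/H2O (4:1), 40 °C
Reagents that add atoms: none
Why: Mild aqueous acid hydrolysis of the isopropylidene acetal, under conditions too weak to ionise the benzylic carbinol, so the erythro centres should be retained.

Step 15
Reactants: 27 the bis-benzyl ether
Product: 28 CNP0236429.1, (2S,3R,4S)-4-(4-hydroxy-3,5-dimethoxybenzoyl)-3-(hydroxymethyl)-2-{4-[(1R,2S)-1,3-dihydroxy-1-(4-hydroxy-3-methoxyphenyl)propan-2-yl]oxy-3,5-dimethoxyphenyl}oxolane
Conditions: H2 (1 atm), Pd/C (10 wt%), EtOAc/MeOH, rt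
Reagents that add atoms: none
Why: Hydrogenolysis of the two aryl benzyl ethers over Pd/C, which should be faster than cleavage of the benzylic oxolane C–O bond or reduction of the electron-rich aryl ketone when stopped after two equivalents of H2.

**Compound list**

1 | 4-bromo-2,6-dimethoxyphenol | COc1cc(Br)cc(OC)c1O | starting material
2 | bromoacetic acid | OC(=O)CBr | starting material
3 | 2-(4-bromo-2,6-dimethoxyphenoxy)acetic acid | COc1cc(Br)cc(OC)c1OCC(=O)O | intermediate
4 | 4-benzyl-1,3-oxazolidine-2-thione (a single enantiomer; its centre is drawn without configuration here and in 6, 8 and 9) | S=C1NC(Cc2ccccc2)CO1 | starting material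
5 | 2-(4-bromo-2,6-dimethoxyphenoxy)acetic pivalic anhydride | COc1cc(Br)cc(OC)c1OCC(=O)OC(=O)C(C)(C)C | intermediate
6 | 4-benzyl-3-[2-(4-bromo-2,6-dimethoxyphenoxy)acetyl]-1,3-oxazolidine-2-thione | COc1cc(Br)cc(OC)c1OCC(=O)N1C(Cc2ccccc2)COC1=S | intermediate
7 | 4-(benzyloxy)-3-methoxybenzaldehyde | COc1cc(C=O)ccc1OCc1ccccc1 | starting material
8 | trichlorotitanium (Z)-enolate of 6 | Cl[Ti](Cl)(Cl)O/C(=C\Oc1c(OC)cc(Br)cc1OC)N1C(Cc2ccccc2)COC1=S | intermediate
9 | 4-benzyl-3-[(2R,3R)-3-(4-benzyloxy-3-methoxyphenyl)-2-(4-bromo-2,6-dimethoxyphenoxy)-3-hydroxypropanoyl]-1,3-oxazolidine-2-thione | COc1cc([C@@H](O)[C@H](C(=O)N2C(Cc3ccccc3)COC2=S)Oc2c(OC)cc(Br)cc2OC)ccc1OCc1ccccc1 | intermediate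
10 | (1R,2S)-1-(4-benzyloxy-3-methoxyphenyl)-2-(4-bromo-2,6-dimethoxyphenoxy)propane-1,3-diol | COc1cc([C@@H](O)[C@H](CO)Oc2c(OC)cc(Br)cc2OC)ccc1OCc1ccccc1 | intermediate
11 | (4R,5S)-4-(4-benzyloxy-3-methoxyphenyl)-5-(4-bromo-2,6-dimethoxyphenoxy)-2,2-dimethyl-1,3-dioxane | COc1cc([C@H]2OC(C)(C)OC[C@@H]2Oc2c(OC)cc(Br)cc2OC)ccc1OCc1ccccc1 | intermediate
12 | aryllithium from 11 (ArA-lithium) | COc1cc([C@H]2OC(C)(C)OC[C@@H]2Oc2c(OC)cc([Li])cc2OC)ccc1OCc1ccccc1 | intermediate
13 | 4-{[(4R,5S)-4-(4-benzyloxy-3-methoxyphenyl)-2,2-dimethyl-1,3-dioxan-5-yl]oxy}-3,5-dimethoxybenzaldehyde (ArA-carbaldehyde) | COc1cc([C@H]2OC(C)(C)OC[C@@H]2Oc2c(OC)cc(C=O)cc2OC)ccc1OCc1ccccc1 | intermediate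
14 | 2-(benzyloxy)-5-bromo-1,3-dimethoxybenzene | COc1cc(Br)cc(OC)c1OCc1ccccc1 | intermediate
15 | succinic anhydride | O=C1CCC(=O)O1 | starting material
16 | (4-benzyloxy-3,5-dimethoxyphenyl)lithium | [Li]c1cc(OC)c(OCc2ccccc2)c(OC)c1 | intermediate
17 | 4-(4-benzyloxy-3,5-dimethoxyphenyl)-4-oxobutanoic acid | COc1cc(C(=O)CCC(=O)O)cc(OC)c1OCc1ccccc1 | intermediate
18 | (S)-4-benzyl-1,3-oxazolidin-2-one | O=C1N[C@@H](Cc2ccccc2)CO1 | starting material
19 | 4-(4-benzyloxy-3,5-dimethoxyphenyl)-4-oxobutanoic pivalic anhydride | COc1cc(C(=O)CCC(=O)OC(=O)C(C)(C)C)cc(OC)c1OCc1ccccc1 | intermediate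
20 | (S)-4-benzyl-3-[4-(4-benzyloxy-3,5-dimethoxyphenyl)-4-oxobutanoyl]-1,3-oxazolidin-2-one | COc1cc(C(=O)CCC(=O)N2[C@@H](Cc3ccccc3)COC2=O)cc(OC)c1OCc1ccccc1 | intermediate
21 | (S)-4-benzyl-3-[3-(4-benzyloxy-3,5-dimethoxybenzoyl)but-3-enoyl]-1,3-oxazolidin-2-one | COc1cc(C(=O)C(=C)CC(=O)N2[C@@H](Cc3ccccc3)COC2=O)cc(OC)c1OCc1ccccc1 | intermediate
22 | dibutylboron (Z)-dienolate of 21 | CCCCB(CCCC)O/C(=C\C(=C)C(=O)c1cc(OC)c(OCc2ccccc2)c(OC)c1)N1[C@@H](Cc2ccccc2)COC1=O | intermediate
23 | (S)-4-benzyl-3-{(2S)-3-(ArB-carbonyl)-2-[(S)-ArA(hydroxy)methyl]but-3-enoyl}-1,3-oxazolidin-2-one | COc1cc([C@H]2OC(C)(C)OC[C@@H]2Oc2c(OC)cc([C@@H](O)[C@@H](C(=O)N3[C@@H](Cc4ccccc4)COC3=O)C(=C)C(=O)c3cc(OC)c(OCc4ccccc4)c(OC)c3)cc2OC)ccc1OCc1ccccc1 | intermediate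
24 | (S)-4-benzyl-3-{[(2S,3S,4S)-2-ArA-4-(ArB-carbonyl)oxolan-3-yl]carbonyl}-1,3-oxazolidin-2-one | COc1cc([C@H]2OC(C)(C)OC[C@@H]2Oc2c(OC)cc([C@H]3OC[C@@H](C(=O)c4cc(OC)c(OCc5ccccc5)c(OC)c4)[C@@H]3C(=O)N3[C@@H](Cc4ccccc4)COC3=O)cc2OC)ccc1OCc1ccccc1 | intermediate
25 | [(2S,3R,4S)-2-ArA-4-[ArB(hydroxy)methyl]oxolan-3-yl]methanol, both carbinol epimers | COc1cc([C@H]2OC(C)(C)OC[C@@H]2Oc2c(OC)cc([C@H]3OC[C@@H](C(O)c4cc(OC)c(OCc5ccccc5)c(OC)c4)[C@@H]3CO)cc2OC)ccc1OCc1ccccc1 | intermediate
26 | (2S,3R,4S)-2-ArA-4-(ArB-carbonyl)-3-(hydroxymethyl)oxolane | COc1cc([C@H]2OC(C)(C)OC[C@@H]2Oc2c(OC)cc([C@H]3OC[C@@H](C(=O)c4cc(OC)c(OCc5ccccc5)c(OC)c4)[C@@H]3CO)cc2OC)ccc1OCc1ccccc1 | intermediate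
27 | (2S,3R,4S)-4-(ArB-carbonyl)-3-(hydroxymethyl)-2-{4-[(1R,2S)-1-(4-benzyloxy-3-methoxyphenyl)-1,3-dihydroxypropan-2-yl]oxy-3,5-dimethoxyphenyl}oxolane | COc1cc([C@@H](O)[C@H](CO)Oc2c(OC)cc([C@H]3OC[C@@H](C(=O)c4cc(OC)c(OCc5ccccc5)c(OC)c4)[C@@H]3CO)cc2OC)ccc1OCc1ccccc1 | intermediate
28 | CNP0236429.1 | COc1cc([C@@H](O)[C@H](CO)Oc2c(OC)cc([C@H]3OC[C@@H](C(=O)c4cc(OC)c(O)c(OC)c4)[C@@H]3CO)cc2OC)ccc1O | target

**Count**

Total steps: 15. Longest linear sequence: 11 steps (steps 1–6, then 11–15).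

**Steps most likely to fail**

1. Step 11. Soft enolisation of the cross-conjugated enone imide 21 may be diverted by polymerisation of the enone, γ-attack of the dienolate or migration of the exocyclic double bond into conjugation, and the 5-endo ring closure may lag behind these processes. The fallback sets out from the saturated keto imide 20 and changes the order of bond formation. A plain Evans boron aldol of 20 with aldehyde 13 (Bu2BOTf, i-Pr2NEt, CH2Cl2, −78 to 0 °C) should give, with the same control of C2 and C3, the γ-keto syn-aldol adduct (S)-4-benzyl-3-{(2S)-2-[(S)-ArA(hydroxy)methyl]-4-ArB-4-oxobutanoyl}-1,3-oxazolidin-2-one F1. C5 is then introduced last by Mannich-type α-methylenation of the aryl ketone ((CH2O)n, i-Pr2NH·TFA, THF, reflux), which generates 23 with the C2 hydroxyl in place and lets it close; the route is rejoined at 24.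

2. Step 3. The anti (erythro) selectivity may erode with an aryloxy instead of an alkoxy glycolate, and excess TiCl4 may begin to cleave the benzyl ether. The fallback sets out from acid 3. Acylation of (R)-4-benzyl-1,3-oxazolidin-2-one (PivCl, Et3N, LiCl) gives the imide (R)-4-benzyl-3-[2-(4-bromo-2,6-dimethoxyphenoxy)acetyl]-1,3-oxazolidin-2-one F2. The boron-mediated Evans syn aldol with 7 (Bu2BOTf, i-Pr2NEt, CH2Cl2, −78 to 0 °C) gives the (2R,3S) syn adduct F3, whose configuration is secure. LiBH4 then gives the threo diol (1S,2S)-1-(4-benzyloxy-3-methoxyphenyl)-2-(4-bromo-2,6-dimethoxyphenoxy)propane-1,3-diol F4. Selective oxidation of the benzylic alcohol (DDQ, dioxane, rt) gives the ketone (S)-1-(4-benzyloxy-3-methoxyphenyl)-2-(4-bromo-2,6-dimethoxyphenoxy)-3-hydroxypropan-1-one F5, and chelation-controlled reduction (Zn(BH4)2, Et2O, 0 °C) inverts the carbinol centre to the erythro diol; the route is rejoined at 10.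

3. Step 13. Oxidation of the electron-rich secondary benzylic alcohol may be sluggish, while the benzylic C2–H of the oxolane or the primary alcohol begins to be attacked. The fallback sets out from 24 and avoids reducing the ketone at all. Hydrolytic removal of the auxiliary (LiOH, H2O2, THF/H2O, 0 °C) gives the carboxylic acid (2S,3S,4S)-2-ArA-4-(ArB-carbonyl)oxolane-3-carboxylic acid F6. Chemoselective reduction of the acid in the presence of the aryl ketone (BH3·SMe2, THF, 0 °C) gives the hydroxymethyl ketone directly; the route is rejoined at 26.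

**Further compounds**

F1 | step 11 | (S)-4-benzyl-3-{(2S)-2-[(S)-ArA(hydroxy)methyl]-4-ArB-4-oxobutanoyl}-1,3-oxazolidin-2-one | COc1cc([C@H]2OC(C)(C)OC[C@@H]2Oc2c(OC)cc([C@@H](O)[C@@H](C(=O)N3[C@@H](Cc4ccccc4)COC3=O)CC(=O)c3cc(OC)c(OCc4ccccc4)c(OC)c3)cc2OC)ccc1OCc1ccccc1
F2 | step 3 | (R)-4-benzyl-3-[2-(4-bromo-2,6-dimethoxyphenoxy)acetyl]-1,3-oxazolidin-2-one | COc1cc(Br)cc(OC)c1OCC(=O)N1[C@H](Cc2ccccc2)COC1=O
F3 | step 3 | (R)-4-benzyl-3-[(2R,3S)-3-(4-benzyloxy-3-methoxyphenyl)-2-(4-bromo-2,6-dimethoxyphenoxy)-3-hydroxypropanoyl]-1,3-oxazolidin-2-one | COc1cc([C@H](O)[C@H](C(=O)N2[C@H](Cc3ccccc3)COC2=O)Oc2c(OC)cc(Br)cc2OC)ccc1OCc1ccccc1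
F4 | step 3 | (1S,2S)-1-(4-benzyloxy-3-methoxyphenyl)-2-(4-bromo-2,6-dimethoxyphenoxy)propane-1,3-diol | COc1cc([C@H](O)[C@H](CO)Oc2c(OC)cc(Br)cc2OC)ccc1OCc1ccccc1
F5 | step 3 | (S)-1-(4-benzyloxy-3-methoxyphenyl)-2-(4-bromo-2,6-dimethoxyphenoxy)-3-hydroxypropan-1-one | COc1cc(C(=O)[C@H](CO)Oc2c(OC)cc(Br)cc2OC)ccc1OCc1ccccc1
F6 | step 13 | (2S,3S,4S)-2-ArA-4-(ArB-carbonyl)oxolane-3-carboxylic acid | COc1cc([C@H]2OC(C)(C)OC[C@@H]2Oc2c(OC)cc([C@H]3OC[C@@H](C(=O)c4cc(OC)c(OCc5ccccc5)c(OC)c4)[C@@H]3C(=O)O)cc2OC)ccc1OCc1ccccc1
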